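**Plan**

- Briarane numbering is used: C1 is the quaternary carbon, C2–C9 lie in the ten-membered ring, C10 is the ring-fusion CH, C11–C14 complete ring A, C15/C20/C18 are the methyls on C1/C11/C17, C16 is the exo-methylene carbon, and C17/C19 are the lactone CH and C=O.
- Cuts: C6–Cl (from C6–O with inversion); C7–C8 together with O7–C19; C8–C17 (aldol); C2–C3 (acetylide + aldehyde); C9–C8; and the ring A bonds C1–C14 and C10–C11 (Diels–Alder).
- Forward order: ring A is built first, then the C9 arm and the ring oxygen/alkene, then the enyne arm on C2 and the keto ester. A single reductive step then closes the ten-membered ring and the lactone, and the chloride and acetates come last.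
- Enabling feature: C7 and C8 carry vicinal oxygens on the same face of the ten-membered ring, and O7 reaches the C19 carbonyl through C8 and C17 (a five-membered ring). A C7 aldehyde facing a C8 β-keto ester therefore already contains every atom of the diol and of the γ-lactone.
- Stereochemistry: C1, C10 and C11 come from an endo, catalyst-controlled Diels–Alder reaction; C12 from a Rubottom oxidation (also the stable epimer); C9 and C2 from oxazaborolidine reductions. C6 comes from (R)-butane-1,2,4-triol acetonide and is inverted by chloride at the end; C7 and C8 come from the samarium chelate; C17 is set by equilibration.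

Key step: step 30

Remark: the enantiomer of the oxazaborolidinium catalyst that furnishes 7 in step 4 is chosen by trial.

Step 1
Reactants: 1 2,2-dimethoxyacetaldehyde; 2 ethyl 2-(triphenylphosphoranylidene)propanoate
Product: 3 ethyl (E)-4,4-dimethoxy-2-methylbut-2-enoate
Conditions: CH2Cl2, 0 °C to rt
Reagents that add atoms: none
Why: Wittig olefination with a stabilised α-branched ylide should give the trisubstituted (E)-enoate (ester trans to the acetal carbon), the geometry that later places C15 cis to C9.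

Step 2
Reactants: 3 ethyl (E)-4,4-dimethoxy-2-methylbut-2-enoate
Product: 4 ethyl (E)-2-methyl-4-oxobut-2-enoate
Conditions: 1 M aq. HCl, THF, rt
Reagents that add atoms: water, O
Why: Acid-catalysed acetal hydrolysis unmasks the aldehyde without touching the conjugated ester, and the (E) isomer is the stable one.

Step 3
Reactants: 5 (E)-pent-3-en-2-one
Product: 6 (E)-2-(tert-butyldimethylsilyloxy)penta-1,3-diene
Conditions: TBSOTf, Et3N, Et2O, 0 °C
Reagents that add atoms: tert-butyldimethylsilyl trifluoromethanesulfonate, CC(C)(C)[Si](C)(C)OS(=O)(=O)C(F)(F)F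
Why: Soft enolisation (silyl triflate/amine) at the α′-methyl group gives the cross-conjugated 2-silyloxy diene and leaves the (E)-propenyl unit intact.

Step 4
Reactants: 4 ethyl (E)-2-methyl-4-oxobut-2-enoate; 6 (E)-2-(tert-butyldimethylsilyloxy)penta-1,3-diene
Product: 7 ethyl (1S,5S,6S)-3-(tert-butyldimethylsilyloxy)-6-formyl-1,5-dimethylcyclohex-3-ene-1-carboxylate (C1 methyl, C10 formyl and C11 methyl mutually cis)
Conditions: 3,3-diphenyl-1-(2-methylphenyl)tetrahydro-3H-pyrrolo[1,2-c][1,3,2]oxazaborole (20 mol%, enantiomer giving 1S,5S,6S), HNTf2 (18 mol%), CH2Cl2, −78 to −40 °C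
Reagents that add atoms: none
Why: In this Lewis-acid-catalysed Diels–Alder reaction the CH2 terminus of the silyloxy diene bonds to the enal β-carbon (C1) and the methyl-bearing terminus to C10 (para to OSi and ortho to methyl, both matched); suprafacial addition keeps C15 cis to the formyl group, the endo formyl puts C20 cis to C9, and the chiral oxazaborolidinium ion selects the face.

Step 5
Reactants: 8 (tributylstannyl)methanol
Product: 10 tributyl[(4-methoxybenzyloxy)methyl]stannane, via sodium alkoxide 9 (not isolated)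
Conditions: NaH, THF/DMF, 0 °C; then 4-MeOC6H4CH2Cl, Bu4NI (cat.), rt
Reagents that add atoms: 4-methoxybenzyl chloride, COc1ccc(CCl)cc1
Why: Williamson etherification of the stannylmethanol alkoxide gives the precursor of a PMB-protected hydroxymethyl anion.

Step 6
Reactants: 7 Diels–Alder adduct; 10 tributyl[(4-methoxybenzyloxy)methyl]stannane
Product: 12 C9 carbinols (both epimers) carrying C8H2OPMB, via alkoxymethyllithium 11 (not isolated)
Conditions: n-BuLi, THF, −78 °C; then 7, −78 °C; aq. NH4Cl at −78 °C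
Reagents that add atoms: none
Why: Tin–lithium exchange gives the α-alkoxy organolithium, which should add to the aldehyde far faster than to the hindered ester at −78 °C (1,2-addition); the C9 configuration is erased in step 7.

Step 7
Reactants: 12 C9 carbinols
Product: 13 C9 ketone, ethyl 3-(tert-butyldimethylsilyloxy)-6-[(4-methoxybenzyloxy)acetyl]-1,5-dimethylcyclohex-3-ene-1-carboxylate (ring stereocentres as in 7)
Conditions: Dess–Martin periodinane, NaHCO3, CH2Cl2, 0 °C to rt
Reagents that add atoms: none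
Why: Buffered Dess–Martin oxidation of the secondary alcohol spares the silyl enol ether and the PMB ether and sets up a reagent-controlled reduction.

Step 8
Reactants: 13 C9 ketone
Product: 14 (9S)-carbinol
Conditions: (3aS)-1-methyl-3,3-diphenyltetrahydro-3H-pyrrolo[1,2-c][1,3,2]oxazaborole (20 mol%), catecholborane, toluene, −78 °C
Reagents that add atoms: none
Why: In this Corey–Bakshi–Shibata reduction the ring carbon C10 is the large and CH2OPMB the small substituent, so the (S)-catalyst should give 9S, the sense also favoured by Felkin–Anh attack anti to quaternary C1; catecholborane leaves ester and enol ether alone.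

Step 9
Reactants: 14 (9S)-carbinol
Product: 15 (9S)-tert-butyldimethylsilyl ether
Conditions: TBSOTf, 2,6-lutidine, CH2Cl2, −78 to 0 °C
Reagents that add atoms: tert-butyldimethylsilyl trifluoromethanesulfonate, CC(C)(C)[Si](C)(C)OS(=O)(=O)C(F)(F)F
Why: Silylation with the silyl triflate protects O9 before it can lactonise onto the C2 ester.

Step 10
Reactants: 15 (9S)-silyl ether with the C12=C13 silyl enol ether
Product: 17 ring A 13-ketone with 12-OTBS trans to the C11 methyl, via siloxy epoxide 16 (not isolated)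
Conditions: m-CPBA, NaHCO3, CH2Cl2, −20 to 0 °C
Reagents that add atoms: 3-chloroperoxybenzoic acid, OOC(=O)c1cccc(Cl)c1
Why: In this Rubottom oxidation the peracid should attack C12 of the enol ether on the face away from the pseudo-axial C9 side chain, and opening of the siloxy epoxide with 1,4-silyl shift gives the α-silyloxy ketone; this C12 epimer (OTBS equatorial, trans to C20) is also the more stable one, so enolisation cannot erode it.

Step 11
Reactants: 17 ring A 13-ketone
Product: 19 C13 enol triflate (C13=C14), via potassium enolate 18 (not isolated)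
Conditions: KN(SiMe3)2, THF, −78 °C; then PhNTf2, −78 to −20 °C
Reagents that add atoms: N-phenylbis(trifluoromethanesulfonimide), FC(F)(F)S(=O)(=O)N(c1ccccc1)S(=O)(=O)C(F)(F)F
Why: Kinetic deprotonation of an α-silyloxy ketone takes place at the unsubstituted α′-CH2 (C14), and O-sulfonylation of that enolate gives the vinyl triflate (enol triflate formation).

Step 12
Reactants: 19 C13 enol triflate
Product: 20 ring A ethyl ester with C13=C14 and 12-OTBS
Conditions: Pd(OAc)2 (5 mol%), PPh3 (10 mol%), HCO2H, n-Bu3N, DMF, 60 °C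
Reagents that add atoms: none
Why: Palladium-catalysed formate reduction of the vinyl triflate (oxidative addition, decarboxylation of formate to a palladium hydride, reductive elimination) replaces OTf by H and leaves the C13=C14 alkene next to the allylic silyl ether.

Step 13
Reactants: 20 ring A ethyl ester
Product: 21 C2 primary alcohol
Conditions: iBu2AlH, CH2Cl2, −78 to 0 °C; Rochelle salt
Reagents that add atoms: none
Why: Hydride reduction of the neopentyl ester gives the primary alcohol, and silyl and PMB ethers are inert.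

Step 14
Reactants: 21 C2 primary alcohol
Product: 22 C2 aldehyde (ring A fragment)
Conditions: Dess–Martin periodinane, NaHCO3, CH2Cl2, 0 °C to rt
Reagents that add atoms: none
Why: Dess–Martin oxidation gives a neopentyl aldehyde that cannot enolise.

Step 15
Reactants: 23 (R)-2-(2,2-dimethyl-1,3-dioxolan-4-yl)ethanol
Product: 24 (R)-(2,2-dimethyl-1,3-dioxolan-4-yl)acetaldehyde
Conditions: Dess–Martin periodinane, NaHCO3, CH2Cl2, 0 °C to rt
Reagents that add atoms: none
Why: Dess–Martin oxidation of the chiral-pool alcohol; the stereocentre (future C6) is β to the new carbonyl and is not at risk.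

Step 16
Reactants: 24 (R)-(2,2-dimethyl-1,3-dioxolan-4-yl)acetaldehyde
Product: 25 (R)-2-(2,2-dimethyl-1,3-dioxolan-4-yl)prop-2-enal
Conditions: 37% aq. HCHO, pyrrolidine (10 mol%), EtCO2H (10 mol%), i-PrOH, 45 °C
Reagents that add atoms: formaldehyde, C=O
Why: Amine-catalysed Mannich condensation and elimination (α-methylenation of an aldehyde) installs C16 as the exo-methylene group.

Step 17
Reactants: 25 (R)-2-(2,2-dimethyl-1,3-dioxolan-4-yl)prop-2-enal
Product: 26 (R)-4-(4,4-dibromobuta-1,3-dien-2-yl)-2,2-dimethyl-1,3-dioxolane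
Conditions: CBr4, PPh3, Et3N, CH2Cl2, 0 °C
Reagents that add atoms: carbon tetrabromide, BrC(Br)(Br)Br
Why: Corey–Fuchs dibromo-olefination of the enal gives the 1,1-dibromodiene, the latent C3≡C4 alkyne.

Step 18
Reactants: 26 dibromodiene acetonide
Product: 27 (R)-5,5-dibromo-3-methylidenepent-4-ene-1,2-diol
Conditions: AcOH/H2O (4:1), 40 °C
Reagents that add atoms: none
Why: Mild acid hydrolysis of the acetonide frees the diol, and the dibromodiene is stable to acid.

Step 19
Reactants: 27 (R)-5,5-dibromo-3-methylidenepent-4-ene-1,2-diol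
Product: 28 bis(triethylsilyl) ether of 27
Conditions: Et3SiCl, imidazole, CH2Cl2, 0 °C to rt
Reagents that add atoms: chlorotriethylsilane, CC[Si](Cl)(CC)CC
Why: Silylation of both hydroxyls as triethylsilyl ethers, chosen so that first the primary (O7) and later the secondary (O6) ether can be removed in the presence of TBS ethers.

Step 20
Reactants: 28 bis(triethylsilyl) dibromodiene; 22 C2 aldehyde
Product: 30 C2 propargylic alcohols (both epimers), via lithium acetylide 29 (not isolated)
Conditions: n-BuLi (2.1 equiv), THF, −78 °C; then 22, −78 to −40 °C; aq. NH4Cl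
Reagents that add atoms: none
Why: The second half of the Corey–Fuchs sequence (Br–Li exchange, Fritsch–Buttenberg–Wiechell rearrangement, deprotonation) gives the lithium acetylide, which adds to the non-enolisable aldehyde; the C2 mixture is corrected in steps 21 and 22.

Step 21
Reactants: 30 C2 propargylic alcohols
Product: 31 C2 ynone
Conditions: Dess–Martin periodinane, NaHCO3, CH2Cl2, 0 °C to rt
Reagents that add atoms: none
Why: Dess–Martin oxidation of the propargylic alcohols converges both epimers on one ynone.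

Step 22
Reactants: 31 C2 ynone
Product: 32 (2R)-propargylic alcohol (becomes 2S once the alkyne is an alkene)
Conditions: (3aR)-1-methyl-3,3-diphenyltetrahydro-3H-pyrrolo[1,2-c][1,3,2]oxazaborole (30 mol%), catecholborane, toluene, −78 °C
Reagents that add atoms: none
Why: In this Corey–Bakshi–Shibata reduction quaternary C1 is the large and the slim alkynyl group the small substituent, so the (R)-catalyst should deliver hydride to the face that gives the target configuration at C2.

Step 23
Reactants: 32 (2R)-propargylic alcohol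
Product: 33 C2 tert-butyldimethylsilyl ether
Conditions: TBSOTf, 2,6-lutidine, CH2Cl2, −78 to 0 °C
Reagents that add atoms: tert-butyldimethylsilyl trifluoromethanesulfonate, CC(C)(C)[Si](C)(C)OS(=O)(=O)C(F)(F)F
Why: Silyl triflate protection is the reliable way to silylate a hindered secondary alcohol next to a quaternary carbon.

Step 24
Reactants: 33 C2 silyl ether with 8-OPMB
Product: 34 C8 primary alcohol
Conditions: DDQ, CH2Cl2/pH 7 buffer (10:1), 0 °C
Reagents that add atoms: none
Why: Oxidative PMB cleavage (hydride abstraction, hydrolysis of the hemiacetal) frees O8 while the silyl ethers and the enyne, less electron-rich than the later diene, stay untouched.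

Step 25
Reactants: 34 C8 primary alcohol
Product: 35 C8 aldehyde (9-OTBS)
Conditions: Dess–Martin periodinane, NaHCO3, CH2Cl2, 0 °C to rt
Reagents that add atoms: none
Why: Buffered Dess–Martin oxidation gives the α-silyloxy aldehyde without epimerising C9.

Step 26
Reactants: 35 C8 aldehyde; 36 methyl propanoate
Product: 38 β-hydroxy ester (C8 and C17 epimers), via lithium enolate 37 (not isolated)
Conditions: LiN(iPr)2, 36, THF, −78 °C; then 35, −78 °C; aq. NH4Cl
Reagents that add atoms: none
Why: Aldol addition of the ester enolate forms C8–C17; the C8 stereocentre is removed and C17 made labile by the oxidation in step 29.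

Step 27
Reactants: 38 β-hydroxy ester with the C3≡C4 enyne
Product: 39 (3Z)-diene
Conditions: Zn dust activated with Cu(OAc)2 and AgNO3, MeOH/H2O (1:1), 45 °C
Reagents that add atoms: none
Why: Zinc reduction of a conjugated enyne in aqueous methanol (Boland reduction) gives the cis alkene and does not reduce isolated or 1,1-disubstituted alkenes.

Step 28
Reactants: 39 (3Z)-diene
Product: 40 C7 primary alcohol (7,8-diol, 6-OTES kept)
Conditions: HF·pyridine, pyridine, THF, 0 °C
Reagents that add atoms: none
Why: Buffered HF·pyridine cleaves a primary triethylsilyl ether faster than the secondary one and much faster than TBS ethers (selective desilylation).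

Step 29
Reactants: 40 7,8-diol
Product: 41 keto ester aldehyde (C7 aldehyde, C8 ketone of the β-keto ester, C17 epimers)
Conditions: Dess–Martin periodinane (4 equiv), NaHCO3, CH2Cl2, 0 °C to rt
Reagents that add atoms: none
Why: A double Dess–Martin oxidation turns C8–OH into the ketone and C7–OH into the aldehyde under neutral buffered conditions that spare the labile α-silyloxy β,γ-unsaturated aldehyde.

Step 30
Reactants: 41 keto ester aldehyde
Product: 43 tricyclic hydroxy lactone (6-OTES of inverted configuration), via ten-membered diol ester 42 (not isolated)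
Conditions: SmI2 (4 equiv, 0.1 M in THF), 41 added by syringe pump over 8 h (final 2 mM), −78 to 0 °C; then rt, 2 h; aq. NaHCO3
Reagents that add atoms: none
Why: Electron transfer from SmI2 should give a ketyl most readily at the C8 ketone, which is activated by chelation of samarium between the ketone and ester oxygens; this ketyl adds to the C7 aldehyde (or couples with its ketyl after a second electron transfer) while both oxygens sit on trivalent samarium, the closest precedent being samarium diiodide pinacol cyclisations of keto aldehydes to medium rings. The ten-membered ring closes through the C7–C8 bond (10-exo-trig attack of the C8 ketyl on the aldehyde carbon), and the O7 samarium alkoxide then closes the γ-lactone by 5-exo-trig acyl substitution at C19 with loss of methoxide. C7 and C8 are set together: the samarium bridge holds the two oxygens cis, and the face is chosen by the α-silyloxy stereocentres C6 and C9, each turning its silyloxy group away from the forming bond, inside the fold imposed by the Z-diene and the trans arms on C1 and C10. C17 is labile both before (β-keto ester) and after (α to the lactone carbonyl) the coupling and should settle with its methyl trans to C9. The step needs ring closure to outrun β-elimination of the silyloxy groups and intermolecular coupling; slow addition at high dilution, low temperature, the chelating keto ester and the poor leaving ability of silyloxide are meant to secure this.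

Step 31
Reactants: 43 tricyclic hydroxy lactone
Product: 44 C6 alcohol
Conditions: PPTS (0.2 equiv), MeOH/CH2Cl2 (1:4), 0 °C
Reagents that add atoms: none
Why: Acid-catalysed methanolysis removes a secondary triethylsilyl ether far faster than the three TBS ethers (selective desilylation).

Step 32
Reactants: 44 C6 alcohol
Product: 45 (6S)-chloride
Conditions: PPh3, hexachloroacetone, 2,6-di-tert-butylpyridine, CH2Cl2, −20 to 0 °C
Reagents that add atoms: hexachloroacetone, ClC(Cl)(Cl)C(=O)C(Cl)(Cl)Cl
Why: In this Appel-type chlorination the O6 alkoxyphosphonium ion is displaced by chloride in an SN2 step with inversion, under conditions known to convert secondary allylic alcohols without allylic transposition; the tertiary C8 hydroxyl should not react.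

Step 33
Reactants: 45 (6S)-chloride
Product: 46 2,8,9,12-tetraol
Conditions: HF·pyridine, THF, 0 to 40 °C
Reagents that add atoms: none
Why: Fluoride cleavage of the three TBS ethers under acidic, non-basic conditions leaves the lactone and the allylic chloride intact.

Step 34
Reactants: 46 2,8,9,12-tetraol
Product: 47 CNP0076552.1
Conditions: Ac2O, pyridine, DMAP (cat.), CH2Cl2, 0 °C to rt
Reagents that add atoms: acetic anhydride, CC(=O)OC(C)=O
Why: DMAP-catalysed acetylation esterifies the three secondary hydroxyls (O2, O9, O12) while the hindered tertiary C8 hydroxyl stays free.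

**Compound list**

1 | 2,2-dimethoxyacetaldehyde | COC(OC)C=O | starting material
2 | ethyl 2-(triphenylphosphoranylidene)propanoate | CCOC(=O)C(C)=P(c1ccccc1)(c1ccccc1)c1ccccc1 | starting material
3 | ethyl (E)-4,4-dimethoxy-2-methylbut-2-enoate | CCOC(=O)/C(C)=C/C(OC)OC | intermediate
4 | ethyl (E)-2-methyl-4-oxobut-2-enoate | CCOC(=O)/C(C)=C/C=O | intermediate
5 | (E)-pent-3-en-2-one | C/C=C/C(C)=O | starting material
6 | (E)-2-(tert-butyldimethylsilyloxy)penta-1,3-diene | C=C(O[Si](C)(C)C(C)(C)C)/C=C/C | intermediate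
7 | ethyl (1S,5S,6S)-3-(tert-butyldimethylsilyloxy)-6-formyl-1,5-dimethylcyclohex-3-ene-1-carboxylate | CCOC(=O)[C@@]1(C)CC(O[Si](C)(C)C(C)(C)C)=C[C@H](C)[C@@H]1C=O | intermediate
8 | (tributylstannyl)methanol | CCCC[Sn](CCCC)(CCCC)CO | starting material
9 | sodium (tributylstannyl)methoxide | CCCC[Sn](CCCC)(CCCC)C[O-].[Na+] | intermediate
10 | tributyl[(4-methoxybenzyloxy)methyl]stannane | CCCC[Sn](CCCC)(CCCC)COCc1ccc(OC)cc1 | intermediate
11 | (4-methoxybenzyloxy)methyllithium | [Li]COCc1ccc(OC)cc1 | intermediate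
12 | C9 carbinols (both epimers) of the ring A silyl enol ether with C8H2OPMB | CCOC(=O)[C@@]1(C)CC(O[Si](C)(C)C(C)(C)C)=C[C@H](C)[C@@H]1C(O)COCc1ccc(OC)cc1 | intermediate
13 | C9 ketone | CCOC(=O)[C@@]1(C)CC(O[Si](C)(C)C(C)(C)C)=C[C@H](C)[C@@H]1C(=O)COCc1ccc(OC)cc1 | intermediate
14 | (9S)-carbinol | CCOC(=O)[C@@]1(C)CC(O[Si](C)(C)C(C)(C)C)=C[C@H](C)[C@@H]1[C@H](O)COCc1ccc(OC)cc1 | intermediate
15 | (9S)-tert-butyldimethylsilyl ether | CCOC(=O)[C@@]1(C)CC(O[Si](C)(C)C(C)(C)C)=C[C@H](C)[C@@H]1[C@H](O[Si](C)(C)C(C)(C)C)COCc1ccc(OC)cc1 | intermediate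
16 | 12,13-siloxy epoxide (oxygen cis to the C2 ester) | CCOC(=O)[C@@]1(C)C[C@@]2(O[Si](C)(C)C(C)(C)C)O[C@H]2[C@H](C)[C@@H]1[C@H](O[Si](C)(C)C(C)(C)C)COCc1ccc(OC)cc1 | intermediate
17 | ring A 13-ketone, 12-OTBS trans to the C11 methyl | CCOC(=O)[C@@]1(C)CC(=O)[C@@H](O[Si](C)(C)C(C)(C)C)[C@H](C)[C@@H]1[C@H](O[Si](C)(C)C(C)(C)C)COCc1ccc(OC)cc1 | intermediate
18 | potassium C13=C14 enolate of 17 | CCOC(=O)[C@@]1(C)C=C([O-])[C@@H](O[Si](C)(C)C(C)(C)C)[C@H](C)[C@@H]1[C@H](O[Si](C)(C)C(C)(C)C)COCc1ccc(OC)cc1.[K+] | intermediate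
19 | C13 enol triflate | CCOC(=O)[C@@]1(C)C=C(OS(=O)(=O)C(F)(F)F)[C@@H](O[Si](C)(C)C(C)(C)C)[C@H](C)[C@@H]1[C@H](O[Si](C)(C)C(C)(C)C)COCc1ccc(OC)cc1 | intermediate
20 | ring A ethyl ester with C13=C14, 12-OTBS, 9-OTBS, 8-OPMB | CCOC(=O)[C@@]1(C)C=C[C@@H](O[Si](C)(C)C(C)(C)C)[C@H](C)[C@@H]1[C@H](O[Si](C)(C)C(C)(C)C)COCc1ccc(OC)cc1 | intermediate
21 | C2 primary alcohol | OC[C@@]1(C)C=C[C@@H](O[Si](C)(C)C(C)(C)C)[C@H](C)[C@@H]1[C@H](O[Si](C)(C)C(C)(C)C)COCc1ccc(OC)cc1 | intermediate
22 | C2 aldehyde (ring A fragment) | O=C[C@@]1(C)C=C[C@@H](O[Si](C)(C)C(C)(C)C)[C@H](C)[C@@H]1[C@H](O[Si](C)(C)C(C)(C)C)COCc1ccc(OC)cc1 | intermediate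
23 | (R)-2-(2,2-dimethyl-1,3-dioxolan-4-yl)ethanol | OCC[C@@H]1COC(C)(C)O1 | starting material
24 | (R)-(2,2-dimethyl-1,3-dioxolan-4-yl)acetaldehyde | O=CC[C@@H]1COC(C)(C)O1 | intermediate
25 | (R)-2-(2,2-dimethyl-1,3-dioxolan-4-yl)prop-2-enal | C=C(C=O)[C@@H]1COC(C)(C)O1 | intermediate
26 | (R)-4-(4,4-dibromobuta-1,3-dien-2-yl)-2,2-dimethyl-1,3-dioxolane | BrC(Br)=CC(=C)[C@@H]1COC(C)(C)O1 | intermediate
27 | (R)-5,5-dibromo-3-methylidenepent-4-ene-1,2-diol | BrC(Br)=CC(=C)[C@@H](O)CO | intermediate
28 | bis(triethylsilyl) ether of 27 | BrC(Br)=CC(=C)[C@@H](O[Si](CC)(CC)CC)CO[Si](CC)(CC)CC | intermediate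
29 | lithium (R)-3-methylidene-4,5-bis(triethylsilyloxy)pent-1-ynide | [Li]C#CC(=C)[C@@H](O[Si](CC)(CC)CC)CO[Si](CC)(CC)CC | intermediate
30 | C2 propargylic alcohols (both epimers) | OC(C#CC(=C)[C@@H](O[Si](CC)(CC)CC)CO[Si](CC)(CC)CC)[C@@]1(C)C=C[C@@H](O[Si](C)(C)C(C)(C)C)[C@H](C)[C@@H]1[C@H](O[Si](C)(C)C(C)(C)C)COCc1ccc(OC)cc1 | intermediate
31 | C2 ynone | O=C(C#CC(=C)[C@@H](O[Si](CC)(CC)CC)CO[Si](CC)(CC)CC)[C@@]1(C)C=C[C@@H](O[Si](C)(C)C(C)(C)C)[C@H](C)[C@@H]1[C@H](O[Si](C)(C)C(C)(C)C)COCc1ccc(OC)cc1 | intermediate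
32 | (2R)-propargylic alcohol | O[C@@H](C#CC(=C)[C@@H](O[Si](CC)(CC)CC)CO[Si](CC)(CC)CC)[C@@]1(C)C=C[C@@H](O[Si](C)(C)C(C)(C)C)[C@H](C)[C@@H]1[C@H](O[Si](C)(C)C(C)(C)C)COCc1ccc(OC)cc1 | intermediate
33 | C2 tert-butyldimethylsilyl ether | CC(C)(C)[Si](C)(C)O[C@@H](C#CC(=C)[C@@H](O[Si](CC)(CC)CC)CO[Si](CC)(CC)CC)[C@@]1(C)C=C[C@@H](O[Si](C)(C)C(C)(C)C)[C@H](C)[C@@H]1[C@H](O[Si](C)(C)C(C)(C)C)COCc1ccc(OC)cc1 | intermediate
34 | C8 primary alcohol | CC(C)(C)[Si](C)(C)O[C@@H](C#CC(=C)[C@@H](O[Si](CC)(CC)CC)CO[Si](CC)(CC)CC)[C@@]1(C)C=C[C@@H](O[Si](C)(C)C(C)(C)C)[C@H](C)[C@@H]1[C@H](O[Si](C)(C)C(C)(C)C)CO | intermediate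
35 | C8 aldehyde | CC(C)(C)[Si](C)(C)O[C@@H](C#CC(=C)[C@@H](O[Si](CC)(CC)CC)CO[Si](CC)(CC)CC)[C@@]1(C)C=C[C@@H](O[Si](C)(C)C(C)(C)C)[C@H](C)[C@@H]1[C@H](O[Si](C)(C)C(C)(C)C)C=O | intermediate
36 | methyl propanoate | CCC(=O)OC | starting material
37 | lithium enolate of methyl propanoate | CC=C(OC)O[Li] | intermediate
38 | β-hydroxy ester (C8 and C17 epimers), enyne | CC(C)(C)[Si](C)(C)O[C@@H](C#CC(=C)[C@@H](O[Si](CC)(CC)CC)CO[Si](CC)(CC)CC)[C@@]1(C)C=C[C@@H](O[Si](C)(C)C(C)(C)C)[C@H](C)[C@@H]1[C@H](O[Si](C)(C)C(C)(C)C)C(O)C(C)C(=O)OC | intermediate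
39 | (3Z)-diene β-hydroxy ester | CC(C)(C)[Si](C)(C)O[C@@H](/C=C\C(=C)[C@@H](O[Si](CC)(CC)CC)CO[Si](CC)(CC)CC)[C@@]1(C)C=C[C@@H](O[Si](C)(C)C(C)(C)C)[C@H](C)[C@@H]1[C@H](O[Si](C)(C)C(C)(C)C)C(O)C(C)C(=O)OC | intermediate
40 | 7,8-diol (6-OTES) | CC(C)(C)[Si](C)(C)O[C@@H](/C=C\C(=C)[C@@H](O[Si](CC)(CC)CC)CO)[C@@]1(C)C=C[C@@H](O[Si](C)(C)C(C)(C)C)[C@H](C)[C@@H]1[C@H](O[Si](C)(C)C(C)(C)C)C(O)C(C)C(=O)OC | intermediate
41 | keto ester aldehyde (key-step precursor, C17 epimers) | CC(C)(C)[Si](C)(C)O[C@@H](/C=C\C(=C)[C@@H](O[Si](CC)(CC)CC)C=O)[C@@]1(C)C=C[C@@H](O[Si](C)(C)C(C)(C)C)[C@H](C)[C@@H]1[C@H](O[Si](C)(C)C(C)(C)C)C(=O)C(C)C(=O)OC | intermediate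
42 | ten-membered cis-7,8-diol methyl ester | C[C@]12C=C[C@@H](O[Si](C)(C)C(C)(C)C)[C@H](C)[C@@H]1[C@H](O[Si](C)(C)C(C)(C)C)[C@](O)(C(C)C(=O)OC)[C@@H](O)[C@H](O[Si](CC)(CC)CC)C(=C)/C=C\[C@@H]2O[Si](C)(C)C(C)(C)C | intermediate
43 | tricyclic hydroxy lactone, 6-OTES (inverted C6), 2,9,12-tris-OTBS | C[C@]12C=C[C@@H](O[Si](C)(C)C(C)(C)C)[C@H](C)[C@@H]1[C@H](O[Si](C)(C)C(C)(C)C)[C@]1(O)[C@@H](C)C(=O)O[C@H]1[C@H](O[Si](CC)(CC)CC)C(=C)/C=C\[C@@H]2O[Si](C)(C)C(C)(C)C | intermediate
44 | C6 alcohol | C[C@]12C=C[C@@H](O[Si](C)(C)C(C)(C)C)[C@H](C)[C@@H]1[C@H](O[Si](C)(C)C(C)(C)C)[C@]1(O)[C@@H](C)C(=O)O[C@H]1[C@H](O)C(=C)/C=C\[C@@H]2O[Si](C)(C)C(C)(C)C | intermediate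
45 | (6S)-chloride, 2,9,12-tris-OTBS | C[C@]12C=C[C@@H](O[Si](C)(C)C(C)(C)C)[C@H](C)[C@@H]1[C@H](O[Si](C)(C)C(C)(C)C)[C@]1(O)[C@@H](C)C(=O)O[C@H]1[C@@H](Cl)C(=C)/C=C\[C@@H]2O[Si](C)(C)C(C)(C)C | intermediate
46 | 2,8,9,12-tetraol | C[C@]12C=C[C@@H](O)[C@H](C)[C@@H]1[C@H](O)[C@]1(O)[C@@H](C)C(=O)O[C@H]1[C@@H](Cl)C(=C)/C=C\[C@@H]2O | intermediate
47 | CNP0076552.1, (1S,2S,3Z,6S,7R,8R,9S,10S,11R,12R,17R)-2,9,12-triacetoxy-6-chloro-8-hydroxybriara-3,5(16),13-trien-19,7-olide | C=C1/C=C\[C@H](OC(C)=O)[C@@]2(C)C=C[C@@H](OC(C)=O)[C@H](C)[C@@H]2[C@H](OC(C)=O)[C@]2(O)[C@@H](C)C(=O)O[C@H]2[C@H]1Cl | target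

**Step count**

Total: 34 steps. Longest linear sequence: 27 steps (steps 1, 2, 4, 6–14, 20–34).

**Steps most likely to fail**

Step 30. Electron transfer may run ahead of the slow ten-membered ring closure, so that the silyloxy groups next to the ketyl carbons are lost by β-elimination, the carbonyls are simply reduced, or two molecules couple. The fallback sets out from 41 and gives up the homogeneous cascade for a two-stage, surface-templated coupling. Compound 41 is added slowly to low-valent titanium from TiCl3(DME)1.5 and Zn–Cu couple in DME at room temperature, where both carbonyl oxygens are bound to titanium before the C–C bond forms and deoxygenation to the alkene does not yet occur. The diol ester 42 is isolated and then lactonised separately with catalytic DBU in toluene, which also equilibrates C17; the route is rejoined at 43 (no compound outside the list is formed: F0).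

Step 32. Chloride may attack C16 with allylic transposition, or the activated alcohol may ionise or eliminate, because bimolecular substitution at a carbon of the ten-membered ring is slow. The fallback sets out from 44 and uses the neighbouring tertiary hydroxyl as an internal activating group. NaH and 1,1′-sulfonyldiimidazole in THF tie O6 and O8 into the cyclic 6,8-sulfate F1, which is cis-fused to the lactone. LiCl in DMF opens it at the secondary allylic carbon C6 with inversion to the 6-chloro 8-O-sulfate lithium salt F2. Catalytic H2SO4 with one equivalent of water in THF then hydrolyses the sulfate monoester, and the route is rejoined at 45.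

Step 4. Face selection by the catalyst may be poor, the silyloxy diene may be consumed in Mukaiyama-type side reactions at the strong Lewis acid, or the quaternary centre may form too slowly. The fallback sets out from 4 and 6 and moves the control of absolute configuration from the cycloaddition to the reduction. A racemic cycloaddition with Me2AlCl (20 mol%) in CH2Cl2 at −78 °C gives 7 together with the enantiomer of 7 F3. Steps 6 and 7 carry the pair through the enantiomeric carbinols F4 to ketone 13 and the enantiomeric ketone F5. The reduction of step 8 then gives 14 and, from F5, the (9S)-carbinol on the enantiomeric ring F6. F6 is a diastereomer of 14 and is removed by chromatography; the route is rejoined at 14.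

**Further compounds**

F0 | step 30 | none | none
F1 | step 32 | cyclic 6,8-sulfate of 44 | C[C@]12C=C[C@@H](O[Si](C)(C)C(C)(C)C)[C@H](C)[C@@H]1[C@H](O[Si](C)(C)C(C)(C)C)[C@]1(O3)[C@@H](C)C(=O)O[C@H]1[C@H](OS3(=O)=O)C(=C)/C=C\[C@@H]2O[Si](C)(C)C(C)(C)C
F2 | step 32 | 6-chloro 8-O-sulfate lithium salt | C[C@]12C=C[C@@H](O[Si](C)(C)C(C)(C)C)[C@H](C)[C@@H]1[C@H](O[Si](C)(C)C(C)(C)C)[C@]1(OS(=O)(=O)[O-])[C@@H](C)C(=O)O[C@H]1[C@@H](Cl)C(=C)/C=C\[C@@H]2O[Si](C)(C)C(C)(C)C.[Li+]
F3 | step 4 | enantiomer of 7 | CCOC(=O)[C@]1(C)CC(O[Si](C)(C)C(C)(C)C)=C[C@@H](C)[C@H]1C=O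
F4 | step 4 | enantiomeric carbinols (enantiomer of 12, both C9 epimers) | CCOC(=O)[C@]1(C)CC(O[Si](C)(C)C(C)(C)C)=C[C@@H](C)[C@H]1C(O)COCc1ccc(OC)cc1
F5 | step 4 | enantiomeric ketone (enantiomer of 13) | CCOC(=O)[C@]1(C)CC(O[Si](C)(C)C(C)(C)C)=C[C@@H](C)[C@H]1C(=O)COCc1ccc(OC)cc1
F6 | step 4 | (9S)-carbinol on the enantiomeric ring (diastereomer of 14) | CCOC(=O)[C@]1(C)CC(O[Si](C)(C)C(C)(C)C)=C[C@@H](C)[C@H]1[C@H](O)COCc1ccc(OC)cc1
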